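However D reacts, the count of what was charged holds: D that is no longer D has reacted, so the reacted part c is one minus the fraction of D left.

| flask | D | J | remark | time |
|---|---|---|---|---|
| spring | 0.0010 M | 1 mM | run made earlier |  |
| summer | 0.0010 M | 2.2 mM | run made earlier |  |
| autumn | 5.0 × 10⁻⁴ M | 1.5 mM | run made earlier |  |
| flask | 0.0010 M | 1.50 mM |  | 3.0 min |

- spring (time / min: D / %, X / %): 0.250: 84.3, 3.8; 0.833: 59.5, 6.8; 1.33: 46.5, 4.7; 2.00: 36.0, 6.5; 3.00: 24.6, 6.4
- summer (time / min: D / %, X / %): 0.667: 52.7, 12.2; 1.33: 31.3, 12.5; 2.00: 17.4, 15.2; 2.50: 12.0, 13.8; 3.00: 10.0, 12.8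
- autumn (time / min: D / %, X / %): 0.250: 87.6, 8.2; 0.833: 62.0, 13.1; 1.33: 47.0, 16.7; 2.00: 30.8, 18.3; 3.00: 21.3, 17.7

(readings scatter by 1 percentage point)

- part of the D that has reacted at 3.0 min
- share of the unused J that is free and not bound as Q, at 3.0 min

- the earlier runs do not show how much of J is bound; that part of a forecast is a guess

If c_D falls as dc_D/dt = −k c_D, the integral is c_D/c_D,start = exp(−kt), so a single reading gives k = ln(c_D,start/c_D)/t, an average pseudo-first-order constant for the run. At 3.00 min the spring run gives 0.467 /min and the summer run 0.768 /min. Both were charged with D as in the flask, so a straight line can be drawn through them against charged J. Its J slope, the gain in k per unit of J charged at this D, is 0.250 /mM/min, and the line, carried back past the runs, meets zero J at 0.217 /min. For the flask the line gives 0.592 /min, so the reckoning here is c = 83.1%.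

The autumn run looks nearly the same as the flask, with equal J and half the D. Its reading gives 0.515 /min, and it leaves 21.3% of its D. The flask is reckoned to end further on, because with J equal its reckoned constant is larger, which points to a part of the loss of D that speeds up with c_D.

The readings do not show fr. The forecast puts c at 83% (79% to 87%) and fr at 50% (30% to 78%), the fr resting on this ground: “If Q holds one J per D, Q is about 0.72 mM.”

    D + J → G + X (k = 3.80 /M/s)
    J + G ⇌ Q, settled at all times (K = 4.30 × 10⁶ /M)
    2 D → L (k = 3.10 /M/s)
    D + X → E (k = 41.0 /M/s)

The flask gives c = 83.7% and fr = 71.6%. At 3.00 min c_Q is 3.32 × 10⁻⁴ M, while E holds 48.8% of the D charged, each E counted as two. Read back through the integral, this c means a constant of 0.605 /min, against 0.592 /min from the line. Taken down the J slope to a neighbour flask with 6.0 × 10⁻⁴ M of J and D as here, the line gives 0.367 /min, hence a reacted part of 66.7% at 3.0 min; that neighbour flask stands at 67.8%.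

(The readings are simulated for substances that don't exist; the scatter is artificial.)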